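## Retrosynthetic overview

1. Rings are lettered A to H along the chain as written in the SMILES (A = 2,4,6-trihydroxyphenyl end, H = 3,4,5-trihydroxyphenyl end). All eight benzene rings are bought, none is built, and every disconnection is a diaryl ether C–O bond.
2. Last: cleavage of 21 methyl ethers. Before that, ring A is put on the ring B oxygen by copper coupling with 2-iodo-1,3,5-trimethoxybenzene.
3. Key union: the ring C–O–ring D bond, by a one-pot C–H aryloxylation of a ring B–C aldehyde with the ring D–H pentamer phenol (new).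
4. The pentamer phenol comes from two rounds of [Ullmann coupling with one iodo aldehyde block, Dakin oxidation], starting from 3,4,5-trimethoxyphenol (ring H). The block serves first as rings F–G, then as rings D–E.
5. Each two-ring block comes from Ullmann coupling of a hydroxybenzaldehyde with 5-bromo-1,2,3-trimethoxybenzene. The formyl group is the masked phenol and keeps its ring inert to electrophiles. Order of joining: F–G, then H, then D–E, then B–C, then A.

Assumption: the target has no stereocentre and no fixed axis, so the SMILES as given is the whole structure and no enantiomer has to be set.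

Assumption: the trivalent iodine reagent of step 8, hydroxy(tosyloxy)iodo-2,4,6-triisopropylbenzene (TRIP–I(OH)OTs, CC(C)c1cc(C(C)C)c(I(O)OS(=O)(=O)c2ccc(C)cc2)c(C(C)C)c1), is not a catalogue item. It is made beforehand in one flask from commercial 2-iodo-1,3,5-triisopropylbenzene (mCPBA, TsOH·H2O) and is treated as a reagent, not as a route step.

## Route

Step 1
Reactants: 1 syringaldehyde (4-hydroxy-3,5-dimethoxybenzaldehyde); 2 5-bromo-1,2,3-trimethoxybenzene
Product: 3 3,5-dimethoxy-4-(3,4,5-trimethoxyphenoxy)benzaldehyde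
Conditions: CuI (10 mol%), picolinic acid (20 mol%), K3PO4, DMSO, 100 °C, argon
Reagents that add atoms: none
Why: Ullmann diaryl ether synthesis of a hindered but acidic phenol with an unhindered aryl bromide; the formyl group is untouched and later serves as masked phenol and as deactivator of its ring.

Step 2
Reactants: 3 3,5-dimethoxy-4-(3,4,5-trimethoxyphenoxy)benzaldehyde
Product: 4 4-(2-iodo-3,4,5-trimethoxyphenoxy)-3,5-dimethoxybenzaldehyde
Conditions: NIS (1.05 equiv), CF3CO2H (0.3 equiv), MeCN, rt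
Reagents that add atoms: N-iodosuccinimide, O=C1CCC(=O)N1I
Why: Electrophilic aromatic iodination; the trimethoxyphenoxy ring has two equivalent C–H positions (ortho to the aryloxy group, para to a methoxy group) and the formyl-bearing ring is deactivated, so a single regioisomer forms.

Step 3
Reactants: 4 4-(2-iodo-3,4,5-trimethoxyphenoxy)-3,5-dimethoxybenzaldehyde; 5 3,4,5-trimethoxyphenol
Product: 6 trimer aldehyde of rings F–G–H (3,5-dimethoxy-4-[3,4,5-trimethoxy-2-(3,4,5-trimethoxyphenoxy)phenoxy]benzaldehyde)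
Conditions: CuI (10 mol%), picolinic acid (20 mol%), K3PO4, DMSO, 90 °C, argon
Reagents that add atoms: none
Why: Ullmann diaryl ether synthesis of a doubly ortho-substituted aryl iodide with an unhindered, electron-rich phenol, a pairing the picolinic acid system tolerates; it forms the ring G–O–ring H bond.

Step 4
Reactants: 6 trimer aldehyde of rings F–G–H
Product: 8 trimer phenol (3,5-dimethoxy-4-[3,4,5-trimethoxy-2-(3,4,5-trimethoxyphenoxy)phenoxy]phenol), via aryl formate 7 (not isolated)
Conditions: 30% H2O2, H2SO4 (cat.), MeOH/CH2Cl2, rt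
Reagents that add atoms: hydrogen peroxide, OO
Why: Acid-catalysed Dakin oxidation (Baeyer–Villiger-type aryl migration, favoured by the para aryloxy group); the formate is methanolysed in the flask, and methyl and diaryl ethers are inert.

Step 5
Reactants: 4 4-(2-iodo-3,4,5-trimethoxyphenoxy)-3,5-dimethoxybenzaldehyde; 8 trimer phenol
Product: 9 pentamer aldehyde of rings D–H (3,5-dimethoxy-4-[3,4,5-trimethoxy-2-(aryloxy)phenoxy]benzaldehyde; aryloxy = 8 bound through its phenol oxygen)
Conditions: CuI (10 mol%), picolinic acid (20 mol%), K3PO4, DMSO, 90 °C, argon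
Reagents that add atoms: none
Why: Second Ullmann diaryl ether synthesis with the same iodide block, now forming the ring E–O–ring F bond; the phenol of 8 is flanked by two C–H and is the only nucleophile present.

Step 6
Reactants: 9 pentamer aldehyde of rings D–H
Product: 11 pentamer phenol (the phenol corresponding to 9), via aryl formate 10 (not isolated)
Conditions: 30% H2O2, H2SO4 (cat.), MeOH/CH2Cl2, rt
Reagents that add atoms: hydrogen peroxide, OO
Why: Dakin oxidation as in step 4, unmasking the ring D oxygen that will become the ring C–O–ring D ether.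

Step 7
Reactants: 12 3-hydroxy-4,5-dimethoxybenzaldehyde; 2 5-bromo-1,2,3-trimethoxybenzene
Product: 13 3,4-dimethoxy-5-(3,4,5-trimethoxyphenoxy)benzaldehyde
Conditions: CuI (10 mol%), picolinic acid (20 mol%), K3PO4, DMSO, 100 °C, argon
Reagents that add atoms: none
Why: Ullmann diaryl ether synthesis forming the ring B–O–ring C bond; again the formyl ring is the masked phenol and is deactivated toward electrophiles.

Step 8
Reactants: 13 3,4-dimethoxy-5-(3,4,5-trimethoxyphenoxy)benzaldehyde; 11 pentamer phenol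
Product: 15 heptamer aldehyde of rings B–H (3,4-dimethoxy-5-[3,4,5-trimethoxy-2-(aryloxy)phenoxy]benzaldehyde; aryloxy = 11 bound through its phenol oxygen), via iodonium tosylate 14 (not isolated)
Conditions: TRIP–I(OH)OTs (1.4 equiv; TRIP = 2,4,6-triisopropylphenyl), 13 (1.5 equiv), CH2Cl2/CF3CH2OH, rt; evaporate; then 11 (1.0 equiv), Cu(MeCN)4BF4 (10 mol%), iPr2NEt, CH2Cl2, rt to 40 °C
Reagents that add atoms: none
Why: Proposed new method: the trivalent iodine reagent attacks the only electron-rich C–H type of 13 (ring C, ortho to the aryloxy group and para to a methoxy group; ring B is switched off by its formyl group) to give salt 14, and the excess of 13 uses up all the oxidant before the oxidisable phenol 11 is added; monovalent copper then adds oxidatively into the less shielded aryl–iodine bond (the oxygen-flanked ring C carbon, not the isopropyl-flanked TRIP carbon), and the resulting aryl(trivalent copper) phenoxide reductively eliminates the ring C–O–ring D ether; the closest known reaction type is the one-pot copper-catalysed para C–H aryloxylation of electron-rich arenes through transient aryl(mesityl)iodonium salts, which has not been shown for a doubly ortho-oxygenated aryl group (normally the spectator on iodine), with a TRIP auxiliary, or with an oligomeric phenol.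

Step 9
Reactants: 15 heptamer aldehyde of rings B–H
Product: 17 heptamer phenol (the phenol corresponding to 15), via aryl formate 16 (not isolated)
Conditions: 30% H2O2, H2SO4 (cat.), MeOH/CH2Cl2, rt
Reagents that add atoms: hydrogen peroxide, OO
Why: Dakin oxidation, here helped by the methoxy group para to the formyl group, unmasking the ring B oxygen that will carry ring A.

Step 10
Reactants: 17 heptamer phenol; 18 2-iodo-1,3,5-trimethoxybenzene (3 equiv)
Product: 19 henicosa-O-methyl ether of the target (all 21 hydroxyl groups as OMe)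
Conditions: CuI (20 mol%), picolinic acid (40 mol%), K3PO4, DMSO, 100 °C, argon
Reagents that add atoms: none
Why: Ullmann diaryl ether synthesis of the same class as steps 3 and 5 (unhindered phenol, doubly ortho-oxygenated aryl iodide), forming the ring A–O–ring B bond and completing the carbon–oxygen skeleton.

Step 11
Reactants: 19 henicosa-O-methyl ether of the target
Product: 20 target CNP0175816.0
Conditions: BBr3 (about 40 equiv), CH2Cl2, −78 °C to rt; then H2O, 0 °C, argon; reversed-phase chromatography with degassed acidic eluent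
Reagents that add atoms: none
Why: Lewis-acid ether cleavage; bromide attacks the methyl carbon of each boron-complexed aryl methyl ether, whereas the seven diaryl ether bonds offer no alkyl carbon and survive, and no stereocentre exists to be affected.

## Compound list

1 | syringaldehyde (4-hydroxy-3,5-dimethoxybenzaldehyde) | COc1cc(C=O)cc(OC)c1O | starting material
2 | 5-bromo-1,2,3-trimethoxybenzene | COc1cc(Br)cc(OC)c1OC | starting material
3 | 3,5-dimethoxy-4-(3,4,5-trimethoxyphenoxy)benzaldehyde | COc1cc(C=O)cc(OC)c1Oc1cc(OC)c(OC)c(OC)c1 | intermediate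
4 | 4-(2-iodo-3,4,5-trimethoxyphenoxy)-3,5-dimethoxybenzaldehyde | COc1cc(C=O)cc(OC)c1Oc1cc(OC)c(OC)c(OC)c1I | intermediate
5 | 3,4,5-trimethoxyphenol | COc1cc(O)cc(OC)c1OC | starting material
6 | trimer aldehyde, rings F–G–H: 3,5-dimethoxy-4-[3,4,5-trimethoxy-2-(3,4,5-trimethoxyphenoxy)phenoxy]benzaldehyde | COc1cc(C=O)cc(OC)c1Oc1cc(OC)c(OC)c(OC)c1Oc1cc(OC)c(OC)c(OC)c1 | intermediate
7 | formate ester of 8 | COc1cc(OC=O)cc(OC)c1Oc1cc(OC)c(OC)c(OC)c1Oc1cc(OC)c(OC)c(OC)c1 | intermediate
8 | trimer phenol: 3,5-dimethoxy-4-[3,4,5-trimethoxy-2-(3,4,5-trimethoxyphenoxy)phenoxy]phenol | COc1cc(O)cc(OC)c1Oc1cc(OC)c(OC)c(OC)c1Oc1cc(OC)c(OC)c(OC)c1 | intermediate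
9 | pentamer aldehyde, rings D–H: 3,5-dimethoxy-4-[3,4,5-trimethoxy-2-(aryloxy)phenoxy]benzaldehyde, aryloxy = 8 bound through its phenol oxygen | COc1cc(C=O)cc(OC)c1Oc1cc(OC)c(OC)c(OC)c1Oc1cc(OC)c(Oc2cc(OC)c(OC)c(OC)c2Oc2cc(OC)c(OC)c(OC)c2)c(OC)c1 | intermediate
10 | formate ester of 11 | COc1cc(OC=O)cc(OC)c1Oc1cc(OC)c(OC)c(OC)c1Oc1cc(OC)c(Oc2cc(OC)c(OC)c(OC)c2Oc2cc(OC)c(OC)c(OC)c2)c(OC)c1 | intermediate
11 | pentamer phenol, rings D–H (phenol corresponding to 9) | COc1cc(O)cc(OC)c1Oc1cc(OC)c(OC)c(OC)c1Oc1cc(OC)c(Oc2cc(OC)c(OC)c(OC)c2Oc2cc(OC)c(OC)c(OC)c2)c(OC)c1 | intermediate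
12 | 3-hydroxy-4,5-dimethoxybenzaldehyde | COc1cc(C=O)cc(O)c1OC | starting material
13 | 3,4-dimethoxy-5-(3,4,5-trimethoxyphenoxy)benzaldehyde | COc1cc(C=O)cc(Oc2cc(OC)c(OC)c(OC)c2)c1OC | intermediate
14 | [2-(5-formyl-2,3-dimethoxyphenoxy)-4,5,6-trimethoxyphenyl](2,4,6-triisopropylphenyl)iodonium tosylate | COc1cc(C=O)cc(Oc2cc(OC)c(OC)c(OC)c2[I+]c2c(C(C)C)cc(C(C)C)cc2C(C)C)c1OC.Cc1ccc(S(=O)(=O)[O-])cc1 | intermediate
15 | heptamer aldehyde, rings B–H: 3,4-dimethoxy-5-[3,4,5-trimethoxy-2-(aryloxy)phenoxy]benzaldehyde, aryloxy = 11 bound through its phenol oxygen | COc1cc(C=O)cc(Oc2cc(OC)c(OC)c(OC)c2Oc2cc(OC)c(Oc3cc(OC)c(OC)c(OC)c3Oc3cc(OC)c(Oc4cc(OC)c(OC)c(OC)c4Oc4cc(OC)c(OC)c(OC)c4)c(OC)c3)c(OC)c2)c1OC | intermediate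
16 | formate ester of 17 | COc1cc(OC=O)cc(Oc2cc(OC)c(OC)c(OC)c2Oc2cc(OC)c(Oc3cc(OC)c(OC)c(OC)c3Oc3cc(OC)c(Oc4cc(OC)c(OC)c(OC)c4Oc4cc(OC)c(OC)c(OC)c4)c(OC)c3)c(OC)c2)c1OC | intermediate
17 | heptamer phenol, rings B–H (phenol corresponding to 15) | COc1cc(O)cc(Oc2cc(OC)c(OC)c(OC)c2Oc2cc(OC)c(Oc3cc(OC)c(OC)c(OC)c3Oc3cc(OC)c(Oc4cc(OC)c(OC)c(OC)c4Oc4cc(OC)c(OC)c(OC)c4)c(OC)c3)c(OC)c2)c1OC | intermediate
18 | 2-iodo-1,3,5-trimethoxybenzene | COc1cc(OC)c(I)c(OC)c1 | starting material
19 | henicosa-O-methyl ether of the target | COc1cc(OC)c(Oc2cc(OC)c(OC)c(Oc3cc(OC)c(OC)c(OC)c3Oc3cc(OC)c(Oc4cc(OC)c(OC)c(OC)c4Oc4cc(OC)c(Oc5cc(OC)c(OC)c(OC)c5Oc5cc(OC)c(OC)c(OC)c5)c(OC)c4)c(OC)c3)c2)c(OC)c1 | intermediate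
20 | CNP0175816.0 (octameric fuhalol-type phlorotannin, C48H34O28) | Oc1cc(O)c(Oc2cc(O)c(O)c(Oc3cc(O)c(O)c(O)c3Oc3cc(O)c(Oc4cc(O)c(O)c(O)c4Oc4cc(O)c(Oc5cc(O)c(O)c(O)c5Oc5cc(O)c(O)c(O)c5)c(O)c4)c(O)c3)c2)c(O)c1 | target

## Step count and risks

Total steps: 11. Longest linear sequence: 10 (steps 1 to 6, then 8 to 11; step 7 is a one-step side branch).

Three steps most likely to fail:

**Step 8 (the new one-pot C–H aryloxylation).** The copper catalyst may transfer the TRIP group or neither aryl group, or salt 14 may oxidise phenol 11. The fallback uses only known chemistry, sets out from 13 and returns at 15. Compound 13 is iodinated as in step 2 (NIS, CF3CO2H, MeCN, rt) to give 3-(2-iodo-3,4,5-trimethoxyphenoxy)-4,5-dimethoxybenzaldehyde F1. F1 is then coupled with 11 under the Ullmann conditions of step 5 (CuI, picolinic acid, K3PO4, DMSO, 90 °C) to give 15. This costs one extra step.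

**Step 10 (ring A by Ullmann coupling).** Iodide 18 is very electron-rich and doubly ortho-substituted, and on the large phenol its reduction to 1,3,5-trimethoxybenzene may outrun coupling. The fallback reverses the polarity, sets out from 17 and returns at 19. Phenol 17 is converted (Tf2O, pyridine, CH2Cl2, 0 °C) into the heptamer aryl triflate F2, an unhindered electrophile. Palladium-catalysed etherification of F2 with commercial 2,4,6-trimethoxyphenol (COc1cc(OC)c(O)c(OC)c1; Pd(OAc)2, tBuXPhos, K3PO4, toluene, 100 °C) gives 19, with the hindered ring now the nucleophile.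

**Step 11 (21-fold demethylation).** Cleavage may stop short, and the free polyphenol is air-sensitive and hard to purify. The fallback changes the end-game to isolation through a protected derivative, sets out from 19 and returns at 20. After BBr3 cleavage and aqueous quench as in step 11, the crude polyphenol is freeze-dried and acetylated without purification (Ac2O, pyridine, DMAP) to the henicosa-O-acetate of the target F3. F3 is stable, is purified on silica, and shows by its OMe signals any under-cleaved material, which is resubmitted to BBr3. Deacetylation with HCl in degassed MeOH under argon at rt gives 20.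

## Further compounds

F1 | step 8 | 3-(2-iodo-3,4,5-trimethoxyphenoxy)-4,5-dimethoxybenzaldehyde | COc1cc(C=O)cc(Oc2cc(OC)c(OC)c(OC)c2I)c1OC
F2 | step 10 | heptamer aryl triflate (trifluoromethanesulfonate of phenol 17) | COc1cc(OS(=O)(=O)C(F)(F)F)cc(Oc2cc(OC)c(OC)c(OC)c2Oc2cc(OC)c(Oc3cc(OC)c(OC)c(OC)c3Oc3cc(OC)c(Oc4cc(OC)c(OC)c(OC)c4Oc4cc(OC)c(OC)c(OC)c4)c(OC)c3)c(OC)c2)c1OC
F3 | step 11 | henicosa-O-acetate of the target | CC(=O)Oc1cc(OC(C)=O)c(Oc2cc(OC(C)=O)c(OC(C)=O)c(Oc3cc(OC(C)=O)c(OC(C)=O)c(OC(C)=O)c3Oc3cc(OC(C)=O)c(Oc4cc(OC(C)=O)c(OC(C)=O)c(OC(C)=O)c4Oc4cc(OC(C)=O)c(Oc5cc(OC(C)=O)c(OC(C)=O)c(OC(C)=O)c5Oc5cc(OC(C)=O)c(OC(C)=O)c(OC(C)=O)c5)c(OC(C)=O)c4)c(OC(C)=O)c3)c2)c(OC(C)=O)c1
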